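The readings were computed for an exercise; scatter was added.

Slowness is what to hunt for here, since a flask read at 40 min or 80 min shows what is still moving then. Theta and epsilon are one recipe, read at two times.

| setting | Tuesday's | Friday's | theta | epsilon |
|---|---|---|---|---|
| substrate | 0.30 M | 0.30 M | 0.30 M | 0.30 M |
| partner | 1 equiv | 1 equiv | 1.00 equiv | 1.00 equiv |
| free catalyst | 4.5 mol% | 6.8 mol% | 9 mol% | 9 mol% |
| second catalyst | 0.5 mol% | 0.5 mol% | 0.5 mol% | 0.5 mol% |
| remark | run made earlier | run made earlier |  |  |
| time |  |  | 40 min | 80 min |

- Tuesday's (time / min: target / %, substrate / %, intermediate / %): 2.00: 21.8, 73.4, 6.4; 4.00: 39.7, 53.4, 5.3; 6.00: 51.9, 39.4, 4.7; 12.0: 76.7, 18.4, 4.9; 25.0: 90.2, 4.3, 2.4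
- Friday's (time / min: target / %, substrate / %, intermediate / %): 5.00: 59.5, 31.1, 7.9; 10.0: 81.6, 11.0, 6.9; 15.0: 87.9, 5.2, 6.2; 20.0: 92.0, 2.3, 3.6; 25.0: 93.5, 0, 2.5

(standard deviation of a reading: 1 percentage point)

* which of these there is most of at the end, counted by the substrate in it, theta (intermediate / substrate / target)
* which of these there is most of at the end, counted by the substrate in it, epsilon (intermediate / substrate / target)
* how much there is at the end of the one of these that leads, in percent of the substrate charged: theta
* how much there is at the end of the one of these that leads, in percent of the substrate charged: epsilon



Read Friday's table row by row. Substrate halves in about 3.33 min between its first two rows, so I scale that to about 2.52 min at 9 mol% free catalyst, which is about 15.9 half-lives by 40 min. Now add the three columns. They give 99.5% at 10.0 min, but 96.0% in the last row, so 4.00% stands in no column. Tuesday's run, with 4.5 mol% free catalyst, ends 3.10% short. Each reading scatters by 1 percentage point, so these gaps are rough.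

My guess is that free catalyst takes up target one for one, into a form no column counts. Friday's gap then means 58.8% of its free catalyst went in 25.0 min. That gives the catching half-life, the time in which free catalyst halves while target stands high: 19.5 min, longer than substrate's. Theta counts 2.05 of these and epsilon 4.10. So I expect target plus intermediate near 93.2% in theta and 91.5% in epsilon.

The forecast names target for both, at 94% and 94.5%, reading the late shortfall as “suggesting a small loss”. Its number rises from theta to epsilon, while mine falls.

The flask gives target in both, 91.9% in theta and 90.9% in epsilon, each lower than the forecast's number.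

    substrate + free catalyst → free catalyst + intermediate (k = 0.190 L mol⁻¹ s⁻¹)
    free catalyst + target → spent catalyst (k = 0.00210 L mol⁻¹ s⁻¹)
    partner + second catalyst + intermediate → second catalyst + target (k = 73.0 L² mol⁻² s⁻¹)

Epsilon stands 1.00 point under theta, so waiting longer costs target here. Substrate's step has >99.9% of its turnover behind it at 40.0 min in epsilon, but the step from free catalyst and target to spent catalyst has 77%. The constants put free catalyst's half-life in theta's end state at 20.0 min, against 2.3 min for substrate at 2.27 min in epsilon.

Now take a neighbour flask, like epsilon but with 0.250 equiv of partner, the limiting reagent there. In my reckoning the catching half-life stretches in proportion to the smaller amount of target, to 73.0 min, so I count 1.10 half-lives, 46.8% free catalyst left and 20.2% target. That flask gives 51.5% free catalyst and 20.6% target.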